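Two questions stand on these flasks, a row of end excesses and its shape, and I reckon both with one ratio.

the same everywhere: left-handed substrate 0.050 M; right-handed substrate 0.050 M

|  | reagent | free catalyst | remark | time |
|---|---|---|---|---|
| delta | 0.11 M | 5.3 mM | run made earlier |  |
| theta | 0.11 M | 52 mM | run made earlier |  |
| Friday's | 0.110 M | 4.0 mM |  | 50 min |
| Monday's | 0.110 M | 12 mM |  | 50 min |
| Tuesday's | 0.110 M | 40 mM |  | 50 min |

| run | time / min | left-handed product / % | right-handed product / % |
|---|---|---|---|
| delta | 4.00 | 12.6 | 0 |
| delta | 12.0 | 20.0 | 0.7 |
| delta | 25.0 | 22.3 | 1.2 |
| delta | 40.0 | 23.1 | 1.3 |
| delta | 50.0 | 24.0 | 0.8 |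
| theta | 4.00 | 46.1 | 3.0 |
| theta | 8.00 | 54.9 | 4.6 |
| theta | 15.0 | 62.0 | 5.1 |
| theta | 25.0 | 65.6 | 5.9 |
| theta | 50.0 | 68.6 | 5.8 |

(readings scatter by 0.3 percentage points)

- free catalyst is single-handed; left-handed substrate and right-handed substrate are mirror images of each other, charged as a racemate, each of them at the stated concentration
- what may be going on: reagent + free catalyst + left-handed substrate -> free catalyst + left-handed product; reagent + free catalyst + right-handed substrate -> free catalyst + right-handed product; left-handed substrate <-> right-handed substrate; reagent + free catalyst -> spent catalyst
- an excess is the difference of the two amounts in percent of their sum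
- "hardly changes" means that all values lie within two and a half points (for a concentration: within two and a half percent of the largest)

- excess of left-handed product over right-handed product at the end for Friday's, Monday's, Tuesday's, in this order
- the shape of the row from first to last (rises all the way / falls all the way / falls, then rises / rises, then falls / hardly changes)

I call the right-handed product made per left-handed product at the end of a run the leak; the excess is then one minus the leak, over one plus the leak. The last right-handed reading in delta is 0.8% against a scatter of 0.3 percentage points, so I pool the last three readings of each run, and this gives a leak of 0.0476 in delta and 0.0856 in theta.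

The catalyst strips left-handed substrate and racemisation refills it. While the two keep pace, right-handed substrate stands above left-handed substrate by a margin in proportion to the stripping, and so to the catalyst. I therefore draw the leak as a straight line in catalyst charge, of slope 8.15 × 10⁻⁴ mM⁻¹: this leak gain, the rise of the leak per unit of catalyst charged, is what I carry. At no catalyst the line gives a leak of 0.0432, which as a reading makes the selectivity factor 23.1; the forecast's reasoning says about 30.

My row is 91.1%, 89.9%, 85.9%. The forecast gives 92.5%, 90.5%, 86%, and its shape is falls all the way, on the ground that “More catalyst strips the left-handed substrate faster than racemisation refills it”. My Friday's figure stands lower than the forecast's.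

The flasks give 91.6%, 90.2%, 86.6%: falls all the way.

    reagent + free catalyst + left-handed substrate → free catalyst + left-handed product (k = 3.00 M⁻² s⁻¹)
    reagent + free catalyst + right-handed substrate → free catalyst + right-handed product (k = 0.120 M⁻² s⁻¹)
    left-handed substrate ⇌ right-handed substrate (k = 0.00150 s⁻¹)
    reagent + free catalyst → spent catalyst (k = 0.0280 M⁻¹ s⁻¹)

In Friday's flask at 3.64 min, the forward racemisation alone has a half-life of 7.7 min for left-handed substrate, against 18 min by the path to left-handed product. At 25.0 min Friday's flask holds 40.1% left-handed against 41.1% right-handed substrate, and Tuesday's holds 14.0% against 17.3%. From Friday's leak of 0.0438, the leak gain carries to an excess of 86.4% for Tuesday's, where the flask gives 86.6%, and of 90.4% for Monday's, where the flask gives 90.2%.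

(The readings come from a simulation with constants of no real substance, noise included.)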